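**Remarks and assumptions**

- Numbering: germacrane numbering is used for every intermediate (C1–C10 ring carbons, C11–C13 the three-carbon branch on C7, C14 on C10, C15 on C4). β is the face of ring A that carries the C7 branch; α is the opposite face.
- Commercial materials assumed: (S)-carvone, 3-bromo-2-methylprop-1-ene, allylmagnesium bromide solution, (E)-2-methylbut-2-en-1-ol and (R)-2-methylbutanoic acid.
- Structure check: the glycol-cleavage precursor needs C6, C7 and C10 as in the target, C1 epimeric to the target, and the ring-fusion hydroxyls cis to each other (here both β); re-derivation from the target confirms this set and no stereodescriptor had to be changed. The periphery is changed: the C7 branch carries its C12 oxygen from step 1, and the C1,C10 glycol is carried as a C1 silyl ether with free C10 hydroxyl instead of a cyclic carbonate.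
- Side-chain configuration: the C8 acyl group is (2S,3R)-2,3-dimethyloxirane-2-carbonyl with the two methyl groups cis, so it derives from the E (tiglate) olefin.

## Structural features

The target is a germacranolide: a ten-membered carbocycle (C1–C10) with a Z trisubstituted olefin C4=C5 (C15 on C4), a trans-fused α-methylene-γ-lactone closed from O6 to C12 across C6–C7, and a trans trisubstituted epoxide at C1–C10 (C14 on C10). C3 carries an (R)-2-methylbutanoate and C8 a (2S,3R)-2,3-dimethyloxirane-2-carboxylate. The ring has six stereocentres (1R,3S,6R,7R,8R,10R): C6, C7 and C8 are contiguous, C1 and C10 are adjacent, and C3 is isolated but allylic; three more lie in the acyl groups. Fragile groups are the methylene lactone (conjugate addition and reduction), the ring epoxide facing a transannular olefin (acid), the glycidic ester, and the allylic C–O bonds at C3 and C6. The real difficulty is the medium ring, which must hold a Z olefin and a trans epoxide, together with telling the C3 and C8 oxygens apart. The key step uses the 1,6-relation of C3 and C8: a C3–C8 bond splits the ring into ring A (C3, C4, C5, C6, C7, C8; the carvone ring, in which C4=C5 is cis by necessity and C7 bears the branch) and ring B (C8, C9, C10, C1, C2, C3). The two acyloxy carbons are then the carbons of a ring-fusion glycol.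

## Logic of the disconnections

**39 to 37.** The C1–O bond of the epoxide is cut, leaving the oxygen on C10. The epoxide would not survive the acid and fluoride used earlier, so it is made last under base. A trans epoxide cannot come from epoxidation of an olefin that was cis in ring B, but it does come from a syn glycol by inversion at one carbon. The forward step must sulfonylate only the C1 hydroxyl (the single secondary hydroxyl of 37), displace through 38 with inversion, and use a base that does not add to the methylene lactone.

**37 to 34 to 33.** The lactone C12–O6 bond is cut and C12 returned to a primary allylic alcohol; then the three silyl ethers are restored. The methylene lactone is the group most exposed to hydride and nucleophiles, so it is formed after both reductions and both acylations. The forward oxidation must take the primary allylic alcohol in the presence of three other hydroxyls, and one fluoride step must free O1, O6 and O12.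

**33 to 30 and 31; 30 to 29.** The C3 acyl–oxygen bond is cut, then the C3–H bond (carbinol back to the conjugated ketone). This leaves the enone that the ring cleavage delivers. The reduction must be 1,2-selective and controlled by the reagent, because the face preference of the ten-membered ring is not predictable; the acylation must not epimerise 31.

**29 to 23 and 27; 27 to 25 to 24.** The C8 acyl–oxygen bond is cut; the acid is traced through the epoxy alcohol to the E allylic alcohol. Both side-chain stereocentres then come from one asymmetric epoxidation.

**23 to 22.** The C8–H bond is cut (carbinol back to ketone). The forward reduction must choose the saturated ketone over the enone and one face of C8. The C10 hydroxyl is therefore left free in 22 so that it can deliver hydride internally; it is 1,3-anti to O8 in the target.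

**22 to 20.** The C3–C8 bond is re-formed, turning the 3,8-dione into the cis ring-fusion glycol of a decalin. This removes the medium ring: the Z olefin becomes a ring A olefin, and C6, C7, C10 and C1 become centres on six-membered rings. No macrocyclisation is needed. The forward step needs a cis glycol, no second free vicinal glycol, and gentle handling of a β-oxygenated 1,6-dione.

**20 to 19 to 18 to 17.** The C1–O and C10–O bonds are cut back to the ring B olefin, with exchange of the ring-fusion acetonide and the C1 silyl ether. Syn addition gives C10 as in the target and C1 epimeric, as the last step requires. The addition must occur on the face anti to the ring-fusion oxygens, so these are tied into an acetonide that covers their face. A cyclic carbonate on C1/C10 is avoided: it would be a leaving group β to both ketones of 22 and could not be removed late without harming the esters and the lactone.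

**17 to 16.** The ring B olefin C1=C10 is cut to allyl and methallyl groups. They must be cis on C3 and C8, and the other two olefins must not take part.

**16 to 15 to 13 and 14.** The C2–C3 bond is cut (and the acetonide is returned to the mixed ketal). A free 3,8-dione is avoided: it would enolise through C7 and could lose the C6 silyloxy group. Only one carbonyl addition is used, onto a ketone whose neighbour C8 is already quaternary. The nucleophile must enter anti to the C8 oxygen so that the glycol is cis.

**13 to 12 to 11 to 9.** The C6–O bond is cut. The γ-oxidation is placed after C8 has become quaternary, so enolisation can go only toward C6. The oxidation must be γ-selective, trans to the C7 branch, and must leave the isolated olefins alone.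

**9 to 6 and 7.** The C8–C9 bond is cut. Making the C–C bond after the C–O bond at C8 puts carbon trans and oxygen cis to the C7 branch; this order is what makes the ring-fusion glycol cis after the allyl addition. The step needs C-alkylation of a hindered α-alkoxy enolate and an oxygen protecting group that cannot migrate to the enolate oxygen.

**6 to 5 to 3.** The C8–O bond is cut (enolate hydroxylation), after removal of the mixed ketal.

**3 to 2 to 1.** The C12–O bond is cut. Allylic oxidation of the branch is done first, when the only other olefin is the electron-poor enone; later, C15 on the trisubstituted olefin or the methallyl group would compete.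

## Other disconnections considered

**Alternative 1:** The cuts are C4–C15 and C5–C6, with the ring still open between C2 and C3. In the forward step a propargylic alkoxide (C3–C4–C5) undergoes anti carbomagnesiation by a methylmagnesium halide under cuprous catalysis. The chelated vinylmagnesium at C5 then adds to the C6 aldehyde of a fragment holding C7, C8 and the E olefin C1=C10, giving A1.
- In favour: the Z geometry follows from the anti addition; three components give fourteen skeletal carbons in one flask; the plan is convergent. The E olefin at C1=C10 would allow the trans epoxide by direct late epoxidation with no inversion. On that point, and on step count up to A1, this alternative is better than the chosen plan.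
- Against: the C6 configuration depends on Felkin versus chelate control at an α-branched aldehyde. The ten-membered ring must still be closed at C2–C3 with a Z olefin in the chain, and C3 is set then or later. C13 has to be added late by methylenation, and the face of the late epoxidation rests on the macrocycle conformation.
- Comparison: structurally the chosen plan never cyclises a medium ring and sets every ring stereocentre on a six-membered ring. Mechanistically the carbometalation is as well founded as any step of the chosen plan; the weak link is the ring closure, whereas here it is the face of osmylation. In step economy the alternative would probably be shorter if its ring closure worked.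

**Alternative 2:** The cuts are C7–C11 and C11=C13. In the forward step the sodium salt of a phosphonoacetate bound to O6 opens a C7–C8 epoxide at C7 (5-exo, inversion), forming the lactone and freeing the C8 hydroxyl. The remaining phosphonate anion then methylenates the one-carbon aldehyde in a Horner–Wadsworth–Emmons reaction, giving A2.
- In favour: one operation builds the lactone, sets C7 stereospecifically from an epoxide that asymmetric epoxidation can provide, frees O8 for acylation and installs the exocyclic methylene. For the lactone unit this is better than the chosen plan, which spends an allylic oxidation, a silyl ether and a late oxidative lactonisation on it.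
- Against: 5-exo opening at C7 must beat 6-endo opening at C8. The methylene lactone must then survive the ring closure (C3–C4, from the Z iodoalkene of A2 and a C3 aldehyde) and the C3 chemistry. The closure is again a medium ring, with C3 uncontrolled.
- Comparison: structurally A2 already holds the C6/C7/C8 triad by reagent control, equal to the chosen plan. Mechanistically the risk moves to a macrocyclisation in the presence of a Michael acceptor, which the chosen plan avoids by forming the lactone last. The step count would likely be lower than here.

**Alternative 3:** The cuts are C2–C3 and O–C1. In the forward step hypochlorite oxidation of the C3 aldoxime gives a nitrile oxide conjugated to C4=C5. It adds across the vinyl group on C10 (carbon to C2, oxygen to C1) and closes the ten-membered carbocycle as the bridged isoxazoline A3.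
- In favour: one step closes the ring and installs the C1 oxygen and the C3 carbonyl in masked form. C10 comes from an acyclic monoterpene tertiary allylic alcohol of the chiral pool, so it does not depend on a face selectivity; on this point the alternative is better than the chosen plan (step 12). A3 has C1 and C10 configured as in 18, so the route to the epoxide would be the same (equal).
- Against: a dipolar cycloaddition that forms a ten-membered ring must outrun dimerisation of the nitrile oxide. The C1 configuration is fixed only by chain conformation in the transition state. Hypochlorite meets electron-rich olefins. The saturated lactone of A3 still needs methylenation, and the N–O bond must be cleaved next to a Z olefin.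
- Comparison: structurally both plans place oxygen on C1 and C3 efficiently. Mechanistically the chosen plan swaps a medium-ring cycloaddition for a bond scission that has no entropic penalty. Step counts would be comparable.

Key step: step 15

## Route

Step 1
Reactants: 1 (S)-carvone
Product: 2 (5S)-5-(3-hydroxyprop-1-en-2-yl)-2-methylcyclohex-2-en-1-one
Conditions: SeO2 (cat.), t-BuOOH, CH2Cl2, rt
Reagents that add atoms: selenium dioxide O=[Se]=O (oxygen carrier); tert-butyl hydroperoxide CC(C)(C)OO (terminal oxidant)
Why: Catalytic SeO2 allylic oxidation (ene reaction, then [2,3]-sigmatropic shift, reoxidation by the hydroperoxide); the enone olefin is electron-poor and inert, so only the 1,1-disubstituted olefin reacts, at its methyl group (C12) and not at the ring methine; C7 is untouched.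

Step 2
Reactants: 2 (5S)-5-(3-hydroxyprop-1-en-2-yl)-2-methylcyclohex-2-en-1-one
Product: 3 12-O-tert-butyldiphenylsilyl ether of 2
Conditions: t-BuPh2SiCl, imidazole, CH2Cl2, rt
Reagents that add atoms: tert-butylchlorodiphenylsilane CC(C)(C)[Si](Cl)(c1ccccc1)c1ccccc1
Why: Silylation of the primary allylic alcohol; this silyl group is chosen because it must survive aqueous acetic acid in step 14.

Step 3
Reactants: 3 12-O-tert-butyldiphenylsilyl ether of 2
Product: 5 8α-hydroxy ketone, via sodium enolate 4 (not isolated)
Conditions: NaN(SiMe3)2, THF, −78 °C; 2-(phenylsulfonyl)-3-phenyloxaziridine, −78 °C; aq. NH4Cl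
Reagents that add atoms: 2-(phenylsulfonyl)-3-phenyloxaziridine O=S(=O)(N1OC1c1ccccc1)c1ccccc1
Why: Kinetic deprotonation at C8 gives the cross-conjugated enolate 4, and electrophilic hydroxylation (Davis oxidation) should occur anti to the C7 branch; the C8 configuration is temporary because C8 is enolised again in step 5.

Step 4
Reactants: 5 8α-hydroxy ketone
Product: 6 8-O-(2-methoxypropan-2-yl) ether of 5
Conditions: 2-methoxypropene, PPTS (cat.), CH2Cl2, 0 °C
Reagents that add atoms: 2-methoxypropene COC(C)=C
Why: Acid-catalysed addition of the hydroxyl to the enol ether gives a mixed ketal that cannot migrate to an enolate oxygen (a silyl group could), is stable to amide bases and Grignard reagents, and later hands its isopropylidene unit to the ring-fusion glycol.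

Step 5
Reactants: 6 8-O-(2-methoxypropan-2-yl) ether of 5; 7 3-bromo-2-methylprop-1-ene
Product: 9 8α-methallyl-8β-alkoxy enone, via lithium enolate 8 (not isolated)
Conditions: LiN(iPr)2, THF, −78 °C; then 7, DMPU, −78 to −20 °C
Reagents that add atoms: none
Why: Alkylation of the α-alkoxy ketone enolate 8 with an allylic bromide; allylic strain between the C8 alkoxy group and the C7 branch turns the branch pseudoaxial, so the electrophile should enter anti to it (as in the trans-selective α'-alkylation of carvone), which sets C8 with methallyl α and oxygen β and blocks the α' side for step 6.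

Step 6
Reactants: 9 8α-methallyl-8β-alkoxy enone
Product: 11 3-(tert-butyldimethylsilyloxy)-3,5-diene, via potassium dienolate 10 (not isolated)
Conditions: KN(SiMe3)2, THF, −78 °C; then t-BuMe2SiCl, −78 to 0 °C
Reagents that add atoms: tert-butylchlorodimethylsilane CC(C)(C)[Si](C)(C)Cl
Why: With C8 quaternary the only acidic hydrogens are those on C6, so the extended dienolate 10 forms regiospecifically and is silylated on oxygen to the linear silyl dienol ether.

Step 7
Reactants: 11 3-(tert-butyldimethylsilyloxy)-3,5-diene
Product: 12 6α-hydroxy enone
Conditions: 3-chloroperbenzoic acid, NaHCO3, CH2Cl2, −20 °C; aq. Na2S2O3/NaHCO3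
Reagents that add atoms: 3-chloroperbenzoic acid OOC(=O)c1cccc(Cl)c1
Why: Vinylogous Rubottom oxidation: the peracid epoxidises the electron-rich distal C5=C6 bond and the epoxide opens with push from the silyloxy group to the γ-hydroxy enone; attack anti to the C7 branch and to the pseudoaxial C8 oxygen should place O6 α, trans to the branch as the trans lactone needs, while the isolated 1,1-disubstituted olefins react far more slowly.

Step 8
Reactants: 12 6α-hydroxy enone
Product: 13 6α-(tert-butyldimethylsilyloxy) enone
Conditions: t-BuMe2SiCl, imidazole, DMAP (cat.), DMF, 40 °C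
Reagents that add atoms: tert-butylchlorodimethylsilane CC(C)(C)[Si](C)(C)Cl
Why: Silylation of the secondary allylic alcohol with the silyl chloride (no silyl triflate), which leaves the mixed ketal intact.

Step 9
Reactants: 13 6α-(tert-butyldimethylsilyloxy) enone; 14 allylmagnesium bromide
Product: 15 3α-allyl-3β-hydroxy compound
Conditions: CH2=CHCH2MgBr, THF/Et2O, −78 °C; aq. NH4Cl at −78 °C
Reagents that add atoms: none
Why: 1,2-Addition of an allyl Grignard reagent to the hindered enone carbonyl (cyclic allyl transfer, no conjugate addition); in the favoured half-chair the C7 branch and the C6 silyloxy group are equatorial and the C8 oxygen axial, so attack anti to the axial C8–O bond (Felkin–Anh, also the axial trajectory) should give allyl α and hydroxyl β at C3, cis to O8, whereas a chelated geometry would force methallyl and the C6 silyloxy group syn-diaxial.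

Step 10
Reactants: 15 3α-allyl-3β-hydroxy compound
Product: 16 3β,8β-O-isopropylidene acetal
Conditions: PPTS (cat.), 4 Å molecular sieves, CH2Cl2, rt
Reagents that add atoms: none
Why: Intramolecular transketalisation: acid ionises the mixed ketal with loss of methanol and the neighbouring cis tertiary hydroxyl traps the oxocarbenium ion, giving the acetonide of the ring-fusion glycol, which is to cover the β face of ring B in step 12.

Step 11
Reactants: 16 3β,8β-O-isopropylidene acetal
Product: 17 cis-fused bicyclic diene with the C1=C10 olefin
Conditions: second-generation Grubbs catalyst (5 mol %), CH2Cl2, 40 °C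
Reagents that add atoms: none
Why: Ring-closing metathesis of the cis allyl and methallyl groups gives the trisubstituted cyclohexene of ring B with loss of ethene; the C4=C5 olefin and the hindered branch olefin stay out because their closures would give a bridged or a tetrasubstituted olefin.

Step 12
Reactants: 17 cis-fused bicyclic diene with the C1=C10 olefin
Product: 18 1,10-diol
Conditions: OsO4 (cat.), N-methylmorpholine N-oxide, acetone/H2O, 0 °C to rt
Reagents that add atoms: osmium tetroxide O=[Os](=O)(=O)=O (oxygen carrier); N-methylmorpholine N-oxide C[N+]1([O-])CCOCC1; water O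
Why: Catalytic osmylation (suprafacial [3+2] addition, hydrolysis of the osmate ester) of the most electron-rich and least hindered olefin; an acetonide methyl lies over the ring B face syn to the ring-fusion oxygens, while the face turned to ring A is flanked only by the axial H7 because C4 and C5 are trigonal, so addition anti to the acetonide should set C10 as in the target and C1 epimeric to it, the two hydroxyls being cis by mechanism.

Step 13
Reactants: 18 1,10-diol
Product: 19 1-O-tert-butyldimethylsilyl ether
Conditions: t-BuMe2SiCl, imidazole, DMF, rt
Reagents that add atoms: tert-butylchlorodimethylsilane CC(C)(C)[Si](C)(C)Cl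
Why: Silylation of the only secondary hydroxyl; the tertiary C10 hydroxyl does not react with the silyl chloride, and a silyloxy group at C1 is a poor leaving group β to the coming C3 ketone.

Step 14
Reactants: 19 1-O-tert-butyldimethylsilyl ether
Product: 20 cis-fused decalin-3,8,10-triol
Conditions: AcOH/THF/H2O (3:1:1), rt
Reagents that add atoms: none
Why: Acid hydrolysis of the strained ditertiary ketal; the secondary tert-butyldimethylsilyl ethers and the tert-butyldiphenylsilyl ether should survive dilute acetic acid at room temperature.

Step 15
Reactants: 20 cis-fused decalin-3,8,10-triol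
Product: 22 ten-membered 4Z-ene-3,8-dione, via cyclic lead diester 21 (not isolated)
Conditions: Pb(OAc)4, pyridine, CH2Cl2, 0 °C; cold filtration through Celite
Reagents that add atoms: none
Why: Criegee glycol cleavage: the two cis tertiary hydroxyls at C3 and C8 exchange acetate on tetravalent lead to give the five-membered cyclic diester 21, which fragments in a concerted two-electron step to the C3 and C8 carbonyl groups and divalent Pb(OAc)2. The closest known reaction type is the cleavage of cis ring-fusion diols of bicyclo[4.4.0]decanes to cyclodecane-1,6-diones. The ten-membered ring is not closed by bond formation; it appears by scission of the bond shared by ring A and ring B, so no cyclisation mode has to compete with oligomerisation or transannular strain. No stereocentre forms: C3 and C8 are erased, and C6, C7, C10, C1 and the Z geometry of C4=C5 (cis by necessity in ring A) pass on unchanged. The selectivity needed is cleavage of the C3–C8 glycol only, which the substrate secures because O1 is silylated, so the C10 hydroxyl has no free vicinal partner and its 1,3-relation to the C8 hydroxyl cannot give a five-membered diester. The cis geometry fixed in steps 5 and 9 should make diester formation fast at 0 °C, below the temperatures at which tetravalent lead attacks olefins or forms alkoxy radicals. The two ketones differ (C8 saturated with a β hydroxyl on C10, C3 conjugated), and this is what lets the two esters be placed one after the other. The product is a β-oxygenated 1,6-dione open to transannular aldolisation, so it is kept cold and reduced at once.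

Step 16
Reactants: 22 ten-membered 4Z-ene-3,8-dione
Product: 23 (8R)-8-hydroxy enone
Conditions: Me4NBH(OAc)3, MeCN/AcOH (1:1), −30 °C
Reagents that add atoms: none
Why: Hydroxyl-directed reduction (Evans–Saksena): the C10 hydroxyl exchanges onto boron and hydride is delivered internally through a chair in which both ring branches (C1 on C10, C7 on C8) are equatorial, giving the 1,3-anti diol, that is the 8R carbinol; the conjugated C3 ketone has no hydroxyl in range and is not reduced by triacetoxyborohydride.

Step 17
Reactants: 24 (E)-2-methylbut-2-en-1-ol
Product: 25 [(2R,3R)-2,3-dimethyloxiran-2-yl]methanol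
Conditions: Ti(OiPr)4 (cat.), D-(−)-diethyl tartrate, t-BuOOH, 4 Å molecular sieves, CH2Cl2, −20 °C
Reagents that add atoms: tert-butyl hydroperoxide CC(C)(C)OO
Why: Sharpless asymmetric epoxidation of an E trisubstituted allylic alcohol; the L-tartrate gives 2S,3S epoxides from E allylic alcohols, so the D-tartrate should give the (2R,3R)-epoxy alcohol and set both side-chain stereocentres.

Step 18
Reactants: 25 [(2R,3R)-2,3-dimethyloxiran-2-yl]methanol
Product: 27 (2S,3R)-2,3-dimethyloxirane-2-carboxylic acid, via epoxy aldehyde 26 (not isolated)
Conditions: RuCl3 hydrate (cat.), NaIO4, MeCN/EtOAc/H2O, rt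
Reagents that add atoms: sodium periodate [Na+].[O-][I](=O)(=O)=O; water O
Why: RuO4 formed catalytically oxidises the primary alcohol through aldehyde 26 to the acid without opening the epoxide; the stereocentres are untouched (the C2 descriptor changes from R to S only through the change in priorities).

Step 19
Reactants: 23 (8R)-8-hydroxy enone; 27 (2S,3R)-2,3-dimethyloxirane-2-carboxylic acid
Product: 29 C8 epoxy ester, via mixed anhydride 28 (not isolated)
Conditions: 27, 2,4,6-trichlorobenzoyl chloride, Et3N, THF, rt; then 23, DMAP, toluene, rt
Reagents that add atoms: none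
Why: Yamaguchi esterification: DMAP is acylated at the less hindered carbonyl of mixed anhydride 28 and the acylpyridinium ion esterifies the secondary C8 hydroxyl; the tertiary C10 hydroxyl is not acylated under these conditions.

Step 20
Reactants: 29 C8 epoxy ester
Product: 30 (3S)-3-hydroxy compound
Conditions: (R)-2-methyl-CBS-oxazaborolidine, catecholborane, toluene, −78 °C
Reagents that add atoms: none
Why: Corey–Bakshi–Shibata reduction under catalyst control: the α-methylalkenyl side (C4) acts as the large group and the C2 methylene as the small one, so the (R)-oxazaborolidine should deliver hydride to the face that gives the 3S allylic alcohol; catecholborane at −78 °C reduces 1,2 and does not hydroborate the olefins.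

Step 21
Reactants: 30 (3S)-3-hydroxy compound; 31 (R)-2-methylbutanoic acid
Product: 33 3,8-diester tris-silyl ether, via O-acylisourea 32 (not isolated)
Conditions: 31, DCC, DMAP (cat.), CH2Cl2, 0 °C to rt
Reagents that add atoms: none
Why: Steglich esterification through O-acylisourea 32 and the acylpyridinium ion; at 0 °C with catalytic DMAP the α-stereocentre of the acid should not epimerise, and the tertiary C10 hydroxyl stays free.

Step 22
Reactants: 33 3,8-diester tris-silyl ether
Product: 34 1,6,10,12-tetraol 3,8-diester
Conditions: HF·pyridine, pyridine, THF, 0 °C to rt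
Reagents that add atoms: none
Why: Fluoride cleavage of the three silyl ethers (O1, O6, O12); buffering with pyridine protects the glycidic ester and the allylic esters.

Step 23
Reactants: 34 1,6,10,12-tetraol 3,8-diester
Product: 37 12,6-lactone 1,10-diol, via enal 35 (not isolated), via lactol 36 (not isolated)
Conditions: TEMPO (cat.), PhI(OAc)2, CH2Cl2, rt
Reagents that add atoms: none
Why: Oxoammonium oxidation is selective for the primary allylic alcohol; enal 35 is trapped by the C6 hydroxyl as lactol 36, which is oxidised on to the trans-fused α-methylene lactone, while the secondary C1 and tertiary C10 hydroxyls should survive.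

Step 24
Reactants: 37 12,6-lactone 1,10-diol
Product: 39 target CNP0265335.4, via C1 mesylate 38 (not isolated)
Conditions: MsCl, Et3N, CH2Cl2, −20 °C; then DBU, rt
Reagents that add atoms: none
Why: Selective mesylation of the only secondary hydroxyl, then intramolecular Williamson closure (3-exo-tet): the C10 oxygen displaces the C1 mesylate from the rear, with inversion at C1 and retention at C10, which turns the syn glycol into the trans epoxide; a non-nucleophilic amidine base avoids conjugate addition to the methylene lactone.

## Compound list

1 | (S)-carvone | CC1=CC[C@@H](CC1=O)C(C)=C | starting material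
2 | (5S)-5-(3-hydroxyprop-1-en-2-yl)-2-methylcyclohex-2-en-1-one (C12 alcohol) | CC1=CC[C@@H](CC1=O)C(=C)CO | intermediate
3 | 12-O-tert-butyldiphenylsilyl ether of 2 | CC1=CC[C@@H](CC1=O)C(=C)CO[Si](c2ccccc2)(c2ccccc2)C(C)(C)C | intermediate
4 | sodium enolate of 3 (C3–ONa, C3=C8) | CC1=CC[C@@H](C=C1O[Na])C(=C)CO[Si](c2ccccc2)(c2ccccc2)C(C)(C)C | intermediate
5 | 8α-hydroxy ketone (hydroxyl trans to the C7 branch) | CC1=CC[C@@H]([C@@H](O)C1=O)C(=C)CO[Si](c2ccccc2)(c2ccccc2)C(C)(C)C | intermediate
6 | 8-O-(2-methoxypropan-2-yl) ether of 5 | CC1=CC[C@@H]([C@@H](OC(C)(C)OC)C1=O)C(=C)CO[Si](c2ccccc2)(c2ccccc2)C(C)(C)C | intermediate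
7 | 3-bromo-2-methylprop-1-ene | C=C(C)CBr | starting material
8 | lithium enolate of 6 (C3–OLi, C3=C8) | CC1=CC[C@@H](C(OC(C)(C)OC)=C1O[Li])C(=C)CO[Si](c2ccccc2)(c2ccccc2)C(C)(C)C | intermediate
9 | 8α-methallyl-8β-(2-methoxypropan-2-yloxy) enone | CC1=CC[C@@H]([C@](CC(C)=C)(OC(C)(C)OC)C1=O)C(=C)CO[Si](c2ccccc2)(c2ccccc2)C(C)(C)C | intermediate
10 | potassium extended dienolate of 9 (C3–OK, C3=C4, C5=C6) | CC1=C(O[K])[C@@](CC(C)=C)(OC(C)(C)OC)[C@H](C=C1)C(=C)CO[Si](c2ccccc2)(c2ccccc2)C(C)(C)C | intermediate
11 | 3-(tert-butyldimethylsilyloxy)-3,5-diene from 9 | CC1=C(O[Si](C)(C)C(C)(C)C)[C@@](CC(C)=C)(OC(C)(C)OC)[C@H](C=C1)C(=C)CO[Si](c2ccccc2)(c2ccccc2)C(C)(C)C | intermediate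
12 | 6α-hydroxy enone (hydroxyl trans to the C7 branch) | CC1=C[C@@H](O)[C@@H]([C@](CC(C)=C)(OC(C)(C)OC)C1=O)C(=C)CO[Si](c2ccccc2)(c2ccccc2)C(C)(C)C | intermediate
13 | 6α-(tert-butyldimethylsilyloxy) enone | CC1=C[C@@H](O[Si](C)(C)C(C)(C)C)[C@@H]([C@](CC(C)=C)(OC(C)(C)OC)C1=O)C(=C)CO[Si](c2ccccc2)(c2ccccc2)C(C)(C)C | intermediate
14 | allylmagnesium bromide | C=CC[Mg]Br | starting material
15 | 3α-allyl-3β-hydroxy compound (hydroxyl cis to O8) | CC1=C[C@@H](O[Si](C)(C)C(C)(C)C)[C@@H]([C@](CC(C)=C)(OC(C)(C)OC)[C@@]1(O)CC=C)C(=C)CO[Si](c2ccccc2)(c2ccccc2)C(C)(C)C | intermediate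
16 | 3β,8β-O-isopropylidene acetal (3α-allyl, 8α-methallyl) | CC1=C[C@@H](O[Si](C)(C)C(C)(C)C)[C@@H]([C@]2(CC(C)=C)OC(C)(C)O[C@]12CC=C)C(=C)CO[Si](c3ccccc3)(c3ccccc3)C(C)(C)C | intermediate
17 | cis-fused bicyclic diene (ring B closed, C1=C10 olefin, ring-fusion acetonide) | CC1=C[C@@H](O[Si](C)(C)C(C)(C)C)[C@H](C(=C)CO[Si](c4ccccc4)(c4ccccc4)C(C)(C)C)[C@@]2(OC(C)(C)O3)CC(C)=CC[C@@]123 | intermediate
18 | 1,10-diol (cis, anti to the acetonide on ring B) | CC1=C[C@@H](O[Si](C)(C)C(C)(C)C)[C@H](C(=C)CO[Si](c4ccccc4)(c4ccccc4)C(C)(C)C)[C@@]2(OC(C)(C)O3)C[C@@](C)(O)[C@@H](O)C[C@@]123 | intermediate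
19 | 1-O-tert-butyldimethylsilyl ether of 18 | CC1=C[C@@H](O[Si](C)(C)C(C)(C)C)[C@H](C(=C)CO[Si](c4ccccc4)(c4ccccc4)C(C)(C)C)[C@@]2(OC(C)(C)O3)C[C@@](C)(O)[C@@H](O[Si](C)(C)C(C)(C)C)C[C@@]123 | intermediate
20 | cis-fused decalin-3,8,10-triol (key-step precursor) | O[C@]12C(C)=C[C@@H](O[Si](C)(C)C(C)(C)C)[C@H](C(=C)CO[Si](c3ccccc3)(c3ccccc3)C(C)(C)C)[C@@]1(O)C[C@@](C)(O)[C@@H](O[Si](C)(C)C(C)(C)C)C2 | intermediate
21 | cyclic diacetoxylead diester of the 3,8-glycol of 20 (tetravalent lead) | CC(=O)O[Pb]3(OC(C)=O)O[C@]12C(C)=C[C@@H](O[Si](C)(C)C(C)(C)C)[C@H](C(=C)CO[Si](c4ccccc4)(c4ccccc4)C(C)(C)C)[C@@]1(O3)C[C@@](C)(O)[C@@H](O[Si](C)(C)C(C)(C)C)C2 | intermediate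
22 | ten-membered 4Z-ene-3,8-dione (key-step product) | O=C1/C(C)=C\[C@@H](O[Si](C)(C)C(C)(C)C)[C@H](C(=C)CO[Si](c2ccccc2)(c2ccccc2)C(C)(C)C)C(=O)C[C@@](C)(O)[C@@H](O[Si](C)(C)C(C)(C)C)C1 | intermediate
23 | (8R)-8-hydroxy enone | O=C1/C(C)=C\[C@@H](O[Si](C)(C)C(C)(C)C)[C@H](C(=C)CO[Si](c2ccccc2)(c2ccccc2)C(C)(C)C)[C@H](O)C[C@@](C)(O)[C@@H](O[Si](C)(C)C(C)(C)C)C1 | intermediate
24 | (E)-2-methylbut-2-en-1-ol | C/C=C(\C)CO | starting material
25 | [(2R,3R)-2,3-dimethyloxiran-2-yl]methanol | OC[C@@]1(C)O[C@@H]1C | intermediate
26 | (2S,3R)-2,3-dimethyloxirane-2-carbaldehyde | O=C[C@@]1(C)O[C@@H]1C | intermediate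
27 | (2S,3R)-2,3-dimethyloxirane-2-carboxylic acid | OC(=O)[C@@]1(C)O[C@@H]1C | intermediate
28 | mixed anhydride of 27 with 2,4,6-trichlorobenzoic acid | Clc1cc(Cl)c(C(=O)OC(=O)[C@@]2(C)O[C@@H]2C)c(Cl)c1 | intermediate
29 | C8 (2S,3R)-2,3-dimethyloxirane-2-carboxylate of 23 | O=C1/C(C)=C\[C@@H](O[Si](C)(C)C(C)(C)C)[C@H](C(=C)CO[Si](c2ccccc2)(c2ccccc2)C(C)(C)C)[C@H](OC(=O)[C@@]2(C)O[C@@H]2C)C[C@@](C)(O)[C@@H](O[Si](C)(C)C(C)(C)C)C1 | intermediate
30 | (3S)-3-hydroxy compound | O[C@@H]1/C(C)=C\[C@@H](O[Si](C)(C)C(C)(C)C)[C@H](C(=C)CO[Si](c2ccccc2)(c2ccccc2)C(C)(C)C)[C@H](OC(=O)[C@@]2(C)O[C@@H]2C)C[C@@](C)(O)[C@@H](O[Si](C)(C)C(C)(C)C)C1 | intermediate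
31 | (R)-2-methylbutanoic acid | CC[C@@H](C)C(=O)O | starting material
32 | O-acylisourea from 31 and dicyclohexylcarbodiimide | CC[C@@H](C)C(=O)OC(=NC1CCCCC1)NC1CCCCC1 | intermediate
33 | 3-(R)-2-methylbutanoate 8-epoxy ester, silylated at O1, O6 and O12 | CC[C@@H](C)C(=O)O[C@@H]1/C(C)=C\[C@@H](O[Si](C)(C)C(C)(C)C)[C@H](C(=C)CO[Si](c2ccccc2)(c2ccccc2)C(C)(C)C)[C@H](OC(=O)[C@@]2(C)O[C@@H]2C)C[C@@](C)(O)[C@@H](O[Si](C)(C)C(C)(C)C)C1 | intermediate
34 | 1,6,10,12-tetraol 3,8-diester | CC[C@@H](C)C(=O)O[C@@H]1/C(C)=C\[C@@H](O)[C@H](C(=C)CO)[C@H](OC(=O)[C@@]2(C)O[C@@H]2C)C[C@@](C)(O)[C@@H](O)C1 | intermediate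
35 | C12 enal (1,6,10-triol) | CC[C@@H](C)C(=O)O[C@@H]1/C(C)=C\[C@@H](O)[C@H](C(=C)C=O)[C@H](OC(=O)[C@@]2(C)O[C@@H]2C)C[C@@](C)(O)[C@@H](O)C1 | intermediate
36 | 12,6-lactol (both C12 epimers) | C=C1C(O)O[C@@H]2/C=C(/C)[C@@H](OC(=O)[C@H](C)CC)C[C@H](O)[C@](C)(O)C[C@@H](OC(=O)[C@@]3(C)O[C@@H]3C)[C@@H]12 | intermediate
37 | 12,6-lactone 1,10-diol | C=C1C(=O)O[C@@H]2/C=C(/C)[C@@H](OC(=O)[C@H](C)CC)C[C@H](O)[C@](C)(O)C[C@@H](OC(=O)[C@@]3(C)O[C@@H]3C)[C@@H]12 | intermediate
38 | C1 methanesulfonate of 37 | C=C1C(=O)O[C@@H]2/C=C(/C)[C@@H](OC(=O)[C@H](C)CC)C[C@H](OS(C)(=O)=O)[C@](C)(O)C[C@@H](OC(=O)[C@@]3(C)O[C@@H]3C)[C@@H]12 | intermediate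
39 | CNP0265335.4: (1R,3S,4Z,6R,7R,8R,10R)-1,10-epoxy-3-[(R)-2-methylbutanoyloxy]-8-[(2S,3R)-2,3-dimethyloxirane-2-carbonyloxy]germacra-4,11(13)-dien-12,6-olide | C=C1C(=O)O[C@@H]2/C=C(/C)[C@@H](OC(=O)[C@H](C)CC)C[C@H]3O[C@]3(C)C[C@@H](OC(=O)[C@@]3(C)O[C@@H]3C)[C@@H]12 | target

## Step count and least certain steps

Total: 24 steps (22 in the main line from 1, and 2 for acid 27). Longest linear sequence: 22 steps (steps 1–16 and 19–24).

**Step 15 (key step).** Two processes may interfere. Ligand exchange at the crowded ditertiary glycol may be slow, which would leave time for oxidation elsewhere. The dione may also degrade during isolation by transannular aldolisation, loss of silanol across C6–C7 or C1–C2, or epimerisation at C7. The fallback sets out from 20 and uses a one-electron cleavage with (NH4)2Ce(NO3)6 (tetravalent cerium) in NaHCO3-buffered aqueous MeCN at 0 °C. This goes through alkoxy-radical β-scission, needs no cyclic diester and so does not depend on the glycol geometry. The crude dione 22 is then taken straight into step 16 without chromatography, where the route is rejoined.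

**Step 12.** The osmylation may go with poor or reversed facial selectivity if the acetonide does not outweigh the intrinsic preference of the cis-fused bicycle for its convex face; the wrong face would give the C10 epimer, which cannot be corrected later. The fallback sets out from 17 and uses the Woodward cis-hydroxylation (I2, AgOAc, wet AcOH). The iodonium ion forms on the face that osmium would take, acetate opens it at C10 from the other side, and the acetoxonium ion that displaces iodide at C1 is hydrolysed to the cis hydroxy acetate F2 on the face opposite to that preferred by osmium. Methanolysis (K2CO3, MeOH) returns to 18.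

**Step 5.** The hindered, tetrasubstituted α-alkoxy enolate may alkylate on oxygen or react sluggishly, and proton transfer may lead to the extended dienolate. The fallback sets out from 6: the sodium enolate is acylated on oxygen with 2-methylallyl chloroformate to the enol carbonate F1, and Pd(PPh3)4 (zerovalent palladium) brings about the decarboxylative Tsuji allylation. The enolate and the methallyl-palladium cation recombine at C8 anti to the C7 branch, giving 9.

**Step 16.** The directing effect may be lost if the tertiary C10 hydroxyl exchanges slowly onto boron or is tied up as a transannular hemiketal with C3; this would give low conversion or undirected attack on the wrong face. The fallback sets out from 22: NaBH4 in MeOH/CH2Cl2 at −78 °C reduces the saturated ketone without direction. Any 23 is used as planned; the 8-epi alcohol F3 is esterified with 27 under Mitsunobu conditions (PPh3, diisopropyl azodicarboxylate) with inversion at C8, which rejoins the route at 29.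

**Step 20.** The catalyst may be mismatched with the conformational bias of the ten-membered enone, or borane may be consumed by the free C10 hydroxyl, and the face selectivity would erode. The fallback sets out from 29: Luche reduction (NaBH4, CeCl3, MeOH, −78 °C) under substrate control. Any 30 is used as planned; the 3-epi alcohol F4 is esterified with 31 under Mitsunobu conditions with inversion at the allylic carbinol (allylic transposition being the side reaction to watch), which rejoins the route at 33.

## Further compounds

F1 | step 5 | enol 2-methylallyl carbonate of 6 | CC1=CC[C@@H](C(OC(C)(C)OC)=C1OC(=O)OCC(C)=C)C(=C)CO[Si](c2ccccc2)(c2ccccc2)C(C)(C)C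
F2 | step 12 | 1-O-acetyl derivative of diol 18 (cis hydroxy acetate) | CC1=C[C@@H](O[Si](C)(C)C(C)(C)C)[C@H](C(=C)CO[Si](c4ccccc4)(c4ccccc4)C(C)(C)C)[C@@]2(OC(C)(C)O3)C[C@@](C)(O)[C@@H](OC(C)=O)C[C@@]123
F0 | step 15 | none | none
F3 | step 16 | (8S)-8-hydroxy enone (8-epimer of 23) | O=C1/C(C)=C\[C@@H](O[Si](C)(C)C(C)(C)C)[C@H](C(=C)CO[Si](c2ccccc2)(c2ccccc2)C(C)(C)C)[C@@H](O)C[C@@](C)(O)[C@@H](O[Si](C)(C)C(C)(C)C)C1
F4 | step 20 | (3R)-3-hydroxy compound (3-epimer of 30) | O[C@H]1/C(C)=C\[C@@H](O[Si](C)(C)C(C)(C)C)[C@H](C(=C)CO[Si](c2ccccc2)(c2ccccc2)C(C)(C)C)[C@H](OC(=O)[C@@]2(C)O[C@@H]2C)C[C@@](C)(O)[C@@H](O[Si](C)(C)C(C)(C)C)C1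
A1 | alternative 1 | open-chain Z-ene-1,4-diol carrying fourteen skeletal carbons | OC/C(C)=C\[C@@H](O)[C@H](CC(=O)OC(C)(C)C)[C@H](O[Si](C)(C)C(C)(C)C)C/C(C)=C/COCc1ccc(OC)cc1
A2 | alternative 2 | trans α-methylene lactone with free C8 hydroxyl and Z iodoalkene | C=C1C(=O)O[C@H](/C=C(/C)I)[C@H]1[C@H](O)C/C(C)=C/CCO[Si](C)(C)C(C)(C)C
A3 | alternative 3 | isoxazoline-bridged ten-membered lactone | O=C1C[C@@H]2[C@H](O[Si](C)(C)C(C)(C)C)C[C@@](C)(O[Si](CC)(CC)CC)[C@@H]3CC(=NO3)/C(C)=C\[C@H]2O1
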